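All runs come from a simulation with made-up constants, and the scatter is random.

A leftover opened the dispute: the G in south-east stays near 28.3% at 40.0 h, while in east, with more Q, it is down to 17.9%, so two of us argued over what Q buys.

| flask | G | L | Q | remark | time |
|---|---|---|---|---|---|
| south-east | 0.35 M | 1 equiv | 0.41 equiv | run made earlier |  |
| east | 0.35 M | 1 equiv | 0.69 equiv | run made earlier |  |
| elm | 0.35 M | 1.00 equiv | 0.390 equiv |  | 3.0 d |
| oak | 0.35 M | 1.00 equiv | 0.300 equiv |  | 3.0 d |
| cedar | 0.35 M | 1.00 equiv | 0.510 equiv |  | 3.0 d |

| run | time / h | G / % | X / % |
|---|---|---|---|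
| south-east | 6.00 | 47.6 | 50.9 |
| south-east | 12.0 | 36.4 | 58.7 |
| south-east | 20.0 | 30.9 | 59.6 |
| south-east | 25.0 | 30.9 | 58.6 |
| south-east | 30.0 | 29.1 | 56.0 |
| south-east | 40.0 | 28.3 | 53.9 |
| east | 3.00 | 61.5 | 38.2 |
| east | 5.00 | 49.3 | 49.8 |
| east | 8.00 | 39.1 | 57.9 |
| east | 12.0 | 31.9 | 64.2 |
| east | 20.0 | 23.9 | 67.0 |
| east | 40.0 | 17.9 | 63.0 |

(readings scatter by 0.5 percentage points)

1. part of the G that has reacted at the end, elm
2. part of the G that has reacted at the end, oak
3. part of the G that has reacted at the end, cedar
4. what raising the equivalents of Q from its lowest to its highest value here does to the part of the G that has reacted (changes below 5 percentage points count as none) (it rises / no change / it falls)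

- the numbers in the tables scatter by 0.5 percentage points (one standard deviation)

The first chemist counts equivalents of Q per G reacted, as if Q alone were paid out, and that count reads 0.572 in south-east but 0.840 in east, which she puts down to east still creeping. The second chemist, whose reckoning I take as mine, distrusts a cost that moves so far and counts L and Q together as one limiting reagent. Her toll is the equivalents of L plus Q charged, divided by the share of G reacted at 40.0 h, the last reading of both runs, a ratio of what is paid to what is turned over; it belongs to that moment, and it sinks as the share reacted grows. It reads 1.97 in south-east and 2.06 in east, and I carry the mean, 2.01. Dividing each charge by it gives me 64.6% for oak, 69.1% for elm and 75.0% for cedar, and since these flasks run 3.0 d rather than 40.0 h, I expect slightly more in each.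

The forecast, which sides with the first chemist at “roughly 0.55 equiv Q per G converted”, says 69% for elm, 58% for oak and 78% for cedar, and that the part reacted it rises, parting from my reckoning most at oak.

The flasks give 72.7% for elm, 69.0% for oak and 77.6% for cedar, so the part reacted it rises, by 8.6 percentage points.

    G + L → E + X (k = 0.623 L mol⁻¹ h⁻¹)
    L + E ⇌ J, settled at all times (K = 1400 L mol⁻¹)
    E + Q ⇌ D, settled at all times (K = 18000 L mol⁻¹)
    X → Z (k = 0.00847 h⁻¹)

In cedar the first step gave G a half-life of 0.24 d at 0.128 d, short against 3.0 d, yet at the end G stands at 22% beside free L at 0.84%, with [D] at 0.178 M and [J] at 0.0754 M. The toll now reads 1.88 in oak and 1.95 in cedar, while Q per G reacted runs from 0.435 in oak to 0.657 in cedar, so the first view serves near the charge where it was read, as elm's 0.536 shows.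

For the neighbour with cedar's equivalents and G at 0.087 M, the toll gives 75.0% again; that flask gives 71.0%, with 9.1% of its L and 3.4% of its Q still free.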